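**Retrosynthetic overview**

- Numbering: C1 = carbinol bridgehead; ring A = C1–C2(Ar)–O3–C4–C5; ring B = C5–C6(Ar)–O7–C8–C1. The plan rests on one feature: quaternary C1 carries the methylene C8, and C8 is joined through O7 to C6, so a silicon atom parked on the C6 oxygen can hand C8 to C1 and later be cut out.
- Last disconnection O7–C8 (ring B): the C6 oxygen closes onto C8 after the C8–Si bond has been oxidised to C8–OH; the C6–O bond is never broken, so the endo C6 aryl group is kept.
- Key disconnection C1–C8 plus C2–O3: a silylmethyl radical tethered to the C6 oxygen adds to C1 of a (Z)-silyl enol ether, and the benzylic C2 cation formed by radical–polar crossover is trapped by the C4 oxygen.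
- The enol ether comes from a benzyl ketone (benzylic Grignard reagent on a Weinreb amide); its C5/C6 syn pair is set by an Evans syn-aldol with veratraldehyde.
- Ring order: temporary siloxane ring and ring A together (step 7), ring B last (step 10).

Key step: step 7

Assumption: 3-(tert-butyldimethylsilyloxy)propanoic acid 2 is taken as a catalogue reagent (otherwise one silylation/saponification from methyl 3-hydroxypropanoate); descriptors quoted "in overview numbering" use C1–C8 as defined above.

**Route**

Step 1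
Reactants: 1 (R)-4-benzyl-2-oxazolidinone; 2 3-(tert-butyldimethylsilyloxy)propanoic acid
Product: 4 (R)-4-benzyl-3-[3-(tert-butyldimethylsilyloxy)propanoyl]oxazolidin-2-one, via mixed pivalic anhydride 3 (not isolated)
Conditions: PivCl, Et3N, THF, −20 °C; then LiCl, 1, −20 °C → rt
Reagents that add atoms: none
Why: N-acylation of the oxazolidinone through the pivaloyl mixed anhydride with LiCl/Et3N is a mild standard route to Evans imides from free acids and should leave the silyl ether intact; no stereocentre is formed.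

Step 2
Reactants: 4 (R)-4-benzyl-3-[3-(tert-butyldimethylsilyloxy)propanoyl]oxazolidin-2-one; 5 veratraldehyde
Product: 7 (R)-4-benzyl-3-[(2R,3R)-2-(tert-butyldimethylsilyloxymethyl)-3-(3,4-dimethoxyphenyl)-3-hydroxypropanoyl]oxazolidin-2-one, via dibutylboron Z-enolate 6 (not isolated)
Conditions: Bu2BOTf, i-Pr2NEt, CH2Cl2, −78 → 0 °C; 5, −78 → 0 °C; pH 7 phosphate buffer, MeOH, 30% H2O2, 0 °C
Reagents that add atoms: none
Why: Evans syn-aldol, in which the Z-boron enolate reacts through a Zimmerman–Traxler chair on the face opposite the benzyl group of the (R)-auxiliary and so sets C5 and C6 as the (2R,3R) syn pair; the covalent boron enolate should not expel the β-silyloxy group at low temperature.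

Step 3
Reactants: 7 (R)-4-benzyl-3-[(2R,3R)-2-(tert-butyldimethylsilyloxymethyl)-3-(3,4-dimethoxyphenyl)-3-hydroxypropanoyl]oxazolidin-2-one
Product: 8 (2R,3R)-2-(tert-butyldimethylsilyloxymethyl)-3-(3,4-dimethoxyphenyl)-3-hydroxy-N-methoxy-N-methylpropanamide
Conditions: MeNH(OMe)·HCl, AlMe3, CH2Cl2, −20 → 0 °C; aq. KNaC4H4O6 work-up
Reagents that add atoms: N,O-dimethylhydroxylamine hydrochloride, CNOC.Cl
Why: Weinreb transamidation of an aldol imide by the aluminium amide, assisted by the free β-hydroxyl as its aluminium alkoxide, cleaves the exocyclic acyl–nitrogen bond without epimerising C5 and returns the auxiliary.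

Step 4
Reactants: 8 (2R,3R)-2-(tert-butyldimethylsilyloxymethyl)-3-(3,4-dimethoxyphenyl)-3-hydroxy-N-methoxy-N-methylpropanamide; 9 3,4-dimethoxybenzyl chloride
Product: 11 (3R,4R)-3-(tert-butyldimethylsilyloxymethyl)-1,4-bis(3,4-dimethoxyphenyl)-4-hydroxybutan-2-one, via 3,4-dimethoxybenzylmagnesium chloride 10 (not isolated)
Conditions: 9, Mg, THF, 0 °C (slow addition, dilute); then 8, THF, −20 → 0 °C (3 equiv of 10); aq. NH4Cl
Reagents that add atoms: none
Why: Weinreb ketone synthesis, in which one equivalent of the Grignard reagent deprotonates the hydroxyl and a second adds to give a stable magnesium chelate that releases the ketone only on work-up, so over-addition and enolisation of the product in the flask are excluded.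

Step 5
Reactants: 11 (3R,4R)-3-(tert-butyldimethylsilyloxymethyl)-1,4-bis(3,4-dimethoxyphenyl)-4-hydroxybutan-2-one; 12 (bromomethyl)chlorodimethylsilane
Product: 14 (3R,4R)-3-(tert-butyldimethylsilyloxymethyl)-1,4-bis(3,4-dimethoxyphenyl)-4-[(iodomethyl)dimethylsilyloxy]butan-2-one, via bromomethylsilyl ether 13 (not isolated)
Conditions: 12, imidazole, CH2Cl2, 0 °C; filtration, solvent exchange; NaI, acetone, rt, dark
Reagents that add atoms: sodium iodide, [Na+].[I-]
Why: O-silylation of the secondary alcohol with the chlorosilane followed by Finkelstein exchange of the primary α-silyl bromide are the standard operations for a Nishiyama–Stork tether and touch neither C5 nor C6.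

Step 6
Reactants: 14 (3R,4R)-3-(tert-butyldimethylsilyloxymethyl)-1,4-bis(3,4-dimethoxyphenyl)-4-[(iodomethyl)dimethylsilyloxy]butan-2-one
Product: 15 (1Z,3R,4R)-3-(tert-butyldimethylsilyloxymethyl)-1,4-bis(3,4-dimethoxyphenyl)-4-[(iodomethyl)dimethylsilyloxy]-2-(triethylsilyloxy)but-1-ene
Conditions: TESOTf, Et3N, CH2Cl2, −78 → 0 °C; cold aq. NaHCO3; filtration through basic Al2O3, used at once
Reagents that add atoms: triethylsilyl trifluoromethanesulfonate, CC[Si](CC)(CC)OS(=O)(=O)C(F)(F)F
Why: Soft enolisation of a benzyl ketone removes the more acidic benzylic C2 proton rather than the hindered C5 proton and should give the conjugated (Z)-silyl enol ether with the aryl group anti to C5; the geometry is not decisive because C2 is set only in step 7.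

Step 7
Reactants: 15 (1Z,3R,4R)-3-(tert-butyldimethylsilyloxymethyl)-1,4-bis(3,4-dimethoxyphenyl)-4-[(iodomethyl)dimethylsilyloxy]-2-(triethylsilyloxy)but-1-ene
Product: 16 bicyclic siloxane: ring A tetrahydrofuran (C1, C2, O3, C4, C5) cis-fused across C1–C5 to the six-membered ring C1–C8H2–SiMe2–O–C6–C5; C1 bears OSiEt3; C2 aryl cis to the C1 oxygen; C6 aryl cis to C4; (1R,2R,5R,6R) in overview numbering
Conditions: fac-Ir(ppy)3 (tris(2-phenylpyridinato)iridium, 2 mol%), 2,6-lutidine, degassed MeCN (0.02 M), blue LEDs (450 nm), 25 °C; aq. NaHCO3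
Reagents that add atoms: none
Why: Proposed new method: excited fac-Ir(ppy)3 (trivalent iridium) transfers an electron to the C–I bond, the silylmethyl radical adds to C1 of the styrenyl enol ether in a 6-exo-trig closure of the siloxane ring, and the benzylic C2 radical is oxidised by the tetravalent iridium formed in the first event to a dimethoxybenzylic cation, which the C4 silyl-ether oxygen captures in a five-membered closure of ring A (5-exo-trig on the quinone-methide form) while its silyl group passes to iodide/2,6-lutidine. The closest known reactions are the Nishiyama–Stork silicon-tethered radical cyclisation and the photoredox oxy-alkylation of styrenes by radical–polar crossover; what is new is their union on a silyl enol ether attacked at its oxygen-bearing carbon. The step needs 6-exo attack at C1 over 7-endo attack at C2, and the C2 aryl group secures it, because only the C1 adduct is a benzylic radical and the styrene carries its larger LUMO coefficient at C1 for the nucleophilic α-silyl radical. C1 is set in a chair transition state with the C6 aryl group equatorial, the C4 arm axial and the alkene carbon C2 equatorial, so that C8 ends cis to C6 and C2 cis to C4. C2 is set in the cation capture, where the aryl group should turn to the convex face of the emerging cis-fused bicycle, syn to the C1 oxygen and away from the siloxane ring. Ring closure must outrun a semipinacol shift of the β-silyloxy cation, which the cis-disposed C4 oxygen and the stabilised cation should allow; C5 and C6 are spectators.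

Step 8
Reactants: 16 bicyclic siloxane (as in step 7)
Product: 18 (2R,3S,4R)-2-(3,4-dimethoxyphenyl)-4-[(R)-(3,4-dimethoxyphenyl)(hydroxy)methyl]-3-(hydroxymethyl)tetrahydrofuran-3-ol, via triethylsilyl ether diol 17 (not isolated)
Conditions: 30% H2O2, KF, KHCO3, THF/MeOH (1:1), rt; aq. Na2S2O3, extraction; then Bu4NF, THF, 0 °C → rt
Reagents that add atoms: hydrogen peroxide, OO
Why: Tamao oxidation converts the C8–Si bond of the alkoxysilane into C8–OH and frees the C6 hydroxyl, and Bu4NF then cleaves the triethylsilyl ether wherever it sits; peroxide is applied before the fluoride-only stage so that no β-hydroxysilane meets base alone (Peterson elimination).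

Step 9
Reactants: 18 (2R,3S,4R)-2-(3,4-dimethoxyphenyl)-4-[(R)-(3,4-dimethoxyphenyl)(hydroxy)methyl]-3-(hydroxymethyl)tetrahydrofuran-3-ol
Product: 19 [(2R,3S,4R)-2-(3,4-dimethoxyphenyl)-4-[(R)-(3,4-dimethoxyphenyl)(hydroxy)methyl]-3-hydroxytetrahydrofuran-3-yl]methyl 4-methylbenzenesulfonate
Conditions: TsCl, Et3N, Bu2SnO (5 mol%), CH2Cl2, 0 °C → rt
Reagents that add atoms: p-toluenesulfonyl chloride, Cc1ccc(S(=O)(=O)Cl)cc1
Why: Stannylene-mediated monosulfonylation selects the primary hydroxyl of the 1,2-diol, so the benzylic C6 hydroxyl is not activated and C6 cannot be inverted in the closure that follows.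

Step 10
Reactants: 19 [(2R,3S,4R)-2-(3,4-dimethoxyphenyl)-4-[(R)-(3,4-dimethoxyphenyl)(hydroxy)methyl]-3-hydroxytetrahydrofuran-3-yl]methyl 4-methylbenzenesulfonate
Product: 21 (+)-gmelinol, via spiro-epoxide 20 (not isolated)
Conditions: NaH, THF, 0 → 40 °C; then water
Reagents that add atoms: none
Why: Two Williamson-type closures in sequence, the C1 alkoxide closing the spiro-epoxide (3-exo-tet) and the C6 alkoxide opening it at the methylene C8 (5-exo-tet), give ring B, and direct displacement of the tosylate by the C6 alkoxide leads to the same product; the C1–O and C6–O bonds are never broken, so both configurations are retained and the endo C6 aryl group never passes through a benzylic cation.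

**Compound list**

1 | (R)-4-benzyl-2-oxazolidinone | O=C1N[C@H](Cc2ccccc2)CO1 | starting material
2 | 3-(tert-butyldimethylsilyloxy)propanoic acid | CC(C)(C)[Si](C)(C)OCCC(=O)O | starting material
3 | 3-(tert-butyldimethylsilyloxy)propanoic pivalic anhydride | CC(C)(C)C(=O)OC(=O)CCO[Si](C)(C)C(C)(C)C | intermediate (not isolated)
4 | (R)-4-benzyl-3-[3-(tert-butyldimethylsilyloxy)propanoyl]oxazolidin-2-one | O=C1OC[C@@H](Cc2ccccc2)N1C(=O)CCO[Si](C)(C)C(C)(C)C | intermediate
5 | veratraldehyde (3,4-dimethoxybenzaldehyde) | COc1ccc(C=O)cc1OC | starting material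
6 | dibutylboron (Z)-enolate of 4 | CCCCB(CCCC)O/C(=C\CO[Si](C)(C)C(C)(C)C)N1C(=O)OC[C@H]1Cc1ccccc1 | intermediate (not isolated)
7 | (R)-4-benzyl-3-[(2R,3R)-2-(tert-butyldimethylsilyloxymethyl)-3-(3,4-dimethoxyphenyl)-3-hydroxypropanoyl]oxazolidin-2-one | O=C1OC[C@@H](Cc2ccccc2)N1C(=O)[C@H](CO[Si](C)(C)C(C)(C)C)[C@@H](O)c1ccc(OC)c(OC)c1 | intermediate
8 | (2R,3R)-2-(tert-butyldimethylsilyloxymethyl)-3-(3,4-dimethoxyphenyl)-3-hydroxy-N-methoxy-N-methylpropanamide | CON(C)C(=O)[C@H](CO[Si](C)(C)C(C)(C)C)[C@@H](O)c1ccc(OC)c(OC)c1 | intermediate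
9 | 3,4-dimethoxybenzyl chloride | COc1ccc(CCl)cc1OC | starting material
10 | 3,4-dimethoxybenzylmagnesium chloride | COc1ccc(C[Mg]Cl)cc1OC | intermediate (not isolated)
11 | (3R,4R)-3-(tert-butyldimethylsilyloxymethyl)-1,4-bis(3,4-dimethoxyphenyl)-4-hydroxybutan-2-one | COc1ccc(CC(=O)[C@H](CO[Si](C)(C)C(C)(C)C)[C@@H](O)c2ccc(OC)c(OC)c2)cc1OC | intermediate
12 | (bromomethyl)chlorodimethylsilane | C[Si](C)(Cl)CBr | starting material
13 | (3R,4R)-4-[(bromomethyl)dimethylsilyloxy]-3-(tert-butyldimethylsilyloxymethyl)-1,4-bis(3,4-dimethoxyphenyl)butan-2-one | COc1ccc(CC(=O)[C@H](CO[Si](C)(C)C(C)(C)C)[C@@H](O[Si](C)(C)CBr)c2ccc(OC)c(OC)c2)cc1OC | intermediate (not isolated)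
14 | (3R,4R)-3-(tert-butyldimethylsilyloxymethyl)-1,4-bis(3,4-dimethoxyphenyl)-4-[(iodomethyl)dimethylsilyloxy]butan-2-one | COc1ccc(CC(=O)[C@H](CO[Si](C)(C)C(C)(C)C)[C@@H](O[Si](C)(C)CI)c2ccc(OC)c(OC)c2)cc1OC | intermediate
15 | (1Z,3R,4R)-3-(tert-butyldimethylsilyloxymethyl)-1,4-bis(3,4-dimethoxyphenyl)-4-[(iodomethyl)dimethylsilyloxy]-2-(triethylsilyloxy)but-1-ene | COc1ccc(/C=C(O[Si](CC)(CC)CC)/[C@H](CO[Si](C)(C)C(C)(C)C)[C@@H](O[Si](C)(C)CI)c2ccc(OC)c(OC)c2)cc1OC | intermediate (key-step precursor)
16 | cis-fused siloxane/tetrahydrofuran with C1–OSiEt3, (1R,2R,5R,6R) in overview numbering | COc1ccc([C@H]2OC[C@@H]3[C@H](c4ccc(OC)c(OC)c4)O[Si](C)(C)C[C@]23O[Si](CC)(CC)CC)cc1OC | intermediate (key-step product)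
17 | [(2R,3S,4R)-2-(3,4-dimethoxyphenyl)-4-[(R)-(3,4-dimethoxyphenyl)(hydroxy)methyl]-3-(triethylsilyloxy)tetrahydrofuran-3-yl]methanol | COc1ccc([C@H]2OC[C@H]([C@@H](O)c3ccc(OC)c(OC)c3)[C@@]2(CO)O[Si](CC)(CC)CC)cc1OC | intermediate (not isolated)
18 | (2R,3S,4R)-2-(3,4-dimethoxyphenyl)-4-[(R)-(3,4-dimethoxyphenyl)(hydroxy)methyl]-3-(hydroxymethyl)tetrahydrofuran-3-ol | COc1ccc([C@H]2OC[C@H]([C@@H](O)c3ccc(OC)c(OC)c3)[C@@]2(CO)O)cc1OC | intermediate
19 | [(2R,3S,4R)-2-(3,4-dimethoxyphenyl)-4-[(R)-(3,4-dimethoxyphenyl)(hydroxy)methyl]-3-hydroxytetrahydrofuran-3-yl]methyl 4-methylbenzenesulfonate | COc1ccc([C@H]2OC[C@H]([C@@H](O)c3ccc(OC)c(OC)c3)[C@@]2(COS(=O)(=O)c4ccc(C)cc4)O)cc1OC | intermediate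
20 | (R)-(3,4-dimethoxyphenyl)[(3S,4R,7R)-4-(3,4-dimethoxyphenyl)-1,5-dioxaspiro[2.4]heptan-7-yl]methanol | COc1ccc([C@H]2OC[C@H]([C@@H](O)c3ccc(OC)c(OC)c3)[C@]24CO4)cc1OC | intermediate (not isolated)
21 | (+)-gmelinol, (1S,2R,5R,6R) in overview numbering | COc1ccc([C@H]2OC[C@@H]3[C@H](c4ccc(OC)c(OC)c4)OC[C@]23O)cc1OC | target

**Step count**

Total: 10 steps. Longest linear sequence: 10 steps (1 and 2 to 21; the Grignard reagent 10 is made in the flask within step 4).

**Steps most likely to fail**

Step 7 (key step). Several processes can divert it: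
- Electron transfer to the C–I bond may be slower than triplet energy transfer to the styrene, so that only E/Z isomerisation is seen.
- The radical may attack C2 in the 7-endo mode or abstract the allylic C5 hydrogen.
- The chair preference may be too weak, giving poor facial selectivity at C1 or C2.
- The cation may undergo a semipinacol shift before the C4 oxygen arrives.

Fallback by known chemistry, setting out from 14 and returning at 18:
- SmI2 (samarium diiodide, divalent samarium; THF, −78 → 0 °C) should effect an intramolecular Barbier addition of the iodomethyl group to the ketone. This forms C1–C8 through a chair with the C6 aryl and the C1 benzyl group equatorial and gives the cyclic siloxane carbinol F1. The C1 configuration rests on this model and would have to be confirmed.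
- Tamao oxidation (H2O2, KF, KHCO3) gives the triol F2.
- Acetic anhydride/pyridine acetylates the primary and the benzylic hydroxyl to the diacetate F3. This deactivates the C6–H bond towards hydride abstraction.
- HF·pyridine removes the silyl group to give the primary alcohol F4.
- DDQ (CH2Cl2, 0 °C) abstracts hydride from the electron-rich benzylic C2 methylene, and the C4 hydroxyl closes ring A. The aryl group is expected trans to the C8 arm, giving the tetrahydrofuran diacetate F5.
- K2CO3/MeOH removes the acetates and gives 18.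

Step 4. Possible failures are Wurtz homocoupling while the electron-rich benzylic Grignard reagent is formed, retro-aldol cleavage of the magnesium aldolate, and dehydration of the β-hydroxy ketone on work-up.

Fallback, setting out from 7 and returning at 11:
- Lithium ethanethiolate (EtSH, n-BuLi, THF, 0 °C) displaces the auxiliary and gives the S-ethyl thioester F6.
- A Fukuyama coupling then joins it to 3,4-dimethoxybenzylzinc chloride F7 (from 9, Zn, LiCl, THF). The catalyst is PdCl2(PPh3)2, a divalent palladium precatalyst reduced in the flask to zerovalent palladium. The conditions are neutral and non-basic and should deliver 11 directly.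

Step 10. The epoxide relay may stall at 20. The epoxy alkoxide may instead fragment in a Grob-type process that expels veratraldehyde, or the epoxide may be opened intermolecularly.

Fallback, setting out from 17 (isolated after the buffered peroxide oxidation instead of being desilylated) and returning at 21:
- Sulfonylation of the primary hydroxyl (TsCl, Et3N, Me3N·HCl, CH2Cl2, 0 °C) gives the silyl-protected tosylate F8.
- NaH/THF lets the C6 alkoxide, the only one available, displace the tosylate directly (5-exo-tet) to the triethylsilyl ether of gmelinol F9.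
- Bu4NF gives 21.

**Further compounds**

F1 | step 7 | 4-(3,4-dimethoxybenzyl)-5-(tert-butyldimethylsilyloxymethyl)-6-(3,4-dimethoxyphenyl)-2,2-dimethyl-1-oxa-2-silacyclohexan-4-ol (C1, C5, C6 as in 18) | COc1ccc([C@@H]2O[Si](C)(C)C[C@](O)(Cc3ccc(OC)c(OC)c3)[C@@H]2CO[Si](C)(C)C(C)(C)C)cc1OC
F2 | step 7 | 2-(3,4-dimethoxybenzyl)-3-(tert-butyldimethylsilyloxymethyl)-4-(3,4-dimethoxyphenyl)butane-1,2,4-triol (C1, C5, C6 as in 18) | COc1ccc(C[C@@](O)(CO)[C@H](CO[Si](C)(C)C(C)(C)C)[C@@H](O)c2ccc(OC)c(OC)c2)cc1OC
F3 | step 7 | 1,4-di-O-acetate of F2 | COc1ccc(C[C@@](O)(COC(C)=O)[C@H](CO[Si](C)(C)C(C)(C)C)[C@@H](OC(C)=O)c2ccc(OC)c(OC)c2)cc1OC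
F4 | step 7 | 1,4-di-O-acetyl-2-(3,4-dimethoxybenzyl)-4-(3,4-dimethoxyphenyl)-3-(hydroxymethyl)butane-1,2,4-triol | COc1ccc(C[C@@](O)(COC(C)=O)[C@H](CO)[C@@H](OC(C)=O)c2ccc(OC)c(OC)c2)cc1OC
F5 | step 7 | diacetate of 18 (primary C8 and benzylic C6 acetates) | COc1ccc([C@H]2OC[C@H]([C@@H](OC(C)=O)c3ccc(OC)c(OC)c3)[C@@]2(COC(C)=O)O)cc1OC
F6 | step 4 | S-ethyl (2R,3R)-2-(tert-butyldimethylsilyloxymethyl)-3-(3,4-dimethoxyphenyl)-3-hydroxypropanethioate | CCSC(=O)[C@H](CO[Si](C)(C)C(C)(C)C)[C@@H](O)c1ccc(OC)c(OC)c1
F7 | step 4 | 3,4-dimethoxybenzylzinc chloride | COc1ccc(C[Zn]Cl)cc1OC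
F8 | step 10 | 4-methylbenzenesulfonate of 17 at the primary hydroxyl | COc1ccc([C@H]2OC[C@H]([C@@H](O)c3ccc(OC)c(OC)c3)[C@@]2(COS(=O)(=O)c4ccc(C)cc4)O[Si](CC)(CC)CC)cc1OC
F9 | step 10 | O-triethylsilyl-(+)-gmelinol | COc1ccc([C@H]2OC[C@@H]3[C@H](c4ccc(OC)c(OC)c4)OC[C@]23O[Si](CC)(CC)CC)cc1OC
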